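## Retrosynthetic overview

1. Last operations: chemoselective oxidation of the C1 primary alcohol to the acid and removal of one TBS group. Ring B (5-ylidene-5,6-dihydropyran-2-one) comes from a Stille coupling of a (Z)-2-stannyl allylic alcohol with ethyl (Z)-3-iodoacrylate, followed by lactonisation; the stannane arises by trans-hydrostannation of the C15–C16 alkyne.
2. Ring A (oxolane) closes by intramolecular SN2 displacement of a C9 mesylate by the C6 hydroxyl (inversion), after an Evans–Tishchenko anti-reduction of a β-hydroxy ketone.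
3. Key disconnection C7–C8: chelation-controlled Mukaiyama aldol between a west α-PMB-oxy aldehyde (C1–C7) and the silyl enol ether of an east methyl ketone (C8–C17).
4. West aldehyde from methyl (S)-glycerate acetonide (ynone, Noyori transfer hydrogenation, hydroalumination/iodination, Negishi methylation). East ketone from propargyl alcohol, 1,1,3-trichloropropene and a ketal-protected 3-oxobutylzinc reagent (trans-selective Negishi monoalkylation of the gem-dichloroalkene).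
5. Ring order: ring A first, ring B second.

Assumption: the SMILES is taken at face value ((3E,5R) side chain, (2S,3R,5R)-oxolane, (Z)-vinyl chloride, (E)-exocyclic alkene); positions C1–C17 run from the acid carbon to the lactone OCH2 carbon.

## Route

**West fragment**

Step 1
Reactants: 1 but-3-yn-1-ol
Product: 2 1-[(but-3-yn-1-yloxy)methyl]-4-methoxybenzene
Conditions: NaH, PMBCl, Bu4NI (cat.), THF/DMF, 0 °C → rt
Reagents that add atoms: 4-methoxybenzyl chloride COc1ccc(CCl)cc1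
Why: Williamson ether synthesis; the alkoxide forms in preference to the acetylide and is benzylated, with no stereocentre involved.

Step 2
Reactants: 3 methyl (4S)-2,2-dimethyl-1,3-dioxolane-4-carboxylate
Product: 4 (4S)-N-methoxy-N,2,2-trimethyl-1,3-dioxolane-4-carboxamide
Conditions: MeNHOMe·HCl, i-PrMgCl, THF, −20 °C
Reagents that add atoms: N,O-dimethylhydroxylamine hydrochloride CNOC.Cl
Why: Weinreb amide formation by magnesium amide aminolysis of the ester at low temperature, which leaves the α-alkoxy centre (later C6, ring A C2) untouched.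

Step 3
Reactants: 2 1-[(but-3-yn-1-yloxy)methyl]-4-methoxybenzene; 4 (4S)-N-methoxy-N,2,2-trimethyl-1,3-dioxolane-4-carboxamide
Product: 6 1-[(4S)-2,2-dimethyl-1,3-dioxolan-4-yl]-5-[(4-methoxybenzyl)oxy]pent-2-yn-1-one, via lithium acetylide 5 (not isolated)
Conditions: n-BuLi, THF, −78 °C; then 4, −78 → 0 °C; aq. NH4Cl
Reagents that add atoms: none
Why: Weinreb ketone synthesis; the chelated tetrahedral adduct stops at mono-addition of the acetylide and the α-centre is not epimerised at low temperature.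

Step 4
Reactants: 6 1-[(4S)-2,2-dimethyl-1,3-dioxolan-4-yl]-5-[(4-methoxybenzyl)oxy]pent-2-yn-1-one
Product: 7 (1R)-1-[(4S)-2,2-dimethyl-1,3-dioxolan-4-yl]-5-[(4-methoxybenzyl)oxy]pent-2-yn-1-ol
Conditions: Ru[(S,S)-TsDPEN](p-cymene) (2 mol%), i-PrOH, rt
Reagents that add atoms: none
Why: Noyori asymmetric transfer hydrogenation of an ynone; catalyst control, with the alkyne in the π-recognition site, sets the (R)-carbinol (C5) anti to the neighbouring dioxolane oxygen.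

Step 5
Reactants: 7 (1R)-1-[(4S)-2,2-dimethyl-1,3-dioxolan-4-yl]-5-[(4-methoxybenzyl)oxy]pent-2-yn-1-ol
Product: 9 (1R,2Z)-1-[(4S)-2,2-dimethyl-1,3-dioxolan-4-yl]-3-iodo-5-[(4-methoxybenzyl)oxy]pent-2-en-1-ol, via cyclic vinylalanate 8 (not isolated)
Conditions: NaAlH2(OCH2CH2OMe)2, THF, 0 °C → rt; EtOAc; then I2, −78 → 0 °C
Reagents that add atoms: iodine II
Why: hydroxyl-directed trans-hydroalumination of the propargylic alcohol puts H on C4 and Al on C3, and iodinolysis with retention gives the (Z)-3-iodoallylic alcohol, which fixes the alkene geometry.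

Step 6
Reactants: 9 (1R,2Z)-1-[(4S)-2,2-dimethyl-1,3-dioxolan-4-yl]-3-iodo-5-[(4-methoxybenzyl)oxy]pent-2-en-1-ol
Product: 10 (1R,2E)-1-[(4S)-2,2-dimethyl-1,3-dioxolan-4-yl]-5-[(4-methoxybenzyl)oxy]-3-methylpent-2-en-1-ol
Conditions: MeZnCl (3 equiv), Pd(PPh3)4 (5 mol%), THF, rt → 50 °C
Reagents that add atoms: methylzinc chloride C[Zn]Cl
Why: Negishi cross-coupling proceeds with retention at the alkenyl iodide, so the methyl ends up cis to the carbinol carbon, which is the (E)-trisubstituted alkene of the target.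

Step 7
Reactants: 10 (1R,2E)-1-[(4S)-2,2-dimethyl-1,3-dioxolan-4-yl]-5-[(4-methoxybenzyl)oxy]-3-methylpent-2-en-1-ol
Product: 11 tert-butyl{[(1R,2E)-1-[(4S)-2,2-dimethyl-1,3-dioxolan-4-yl]-5-[(4-methoxybenzyl)oxy]-3-methylpent-2-en-1-yl]oxy}dimethylsilane
Conditions: TBSCl, imidazole, DMF, rt → 40 °C
Reagents that add atoms: tert-butyldimethylsilyl chloride CC(C)(C)[Si](C)(C)Cl
Why: standard silylation; the C5 oxygen must be a non-chelating, non-nucleophilic silyl ether for the aldol and for the later ring closure.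

Step 8
Reactants: 11 tert-butyl{[(1R,2E)-1-[(4S)-2,2-dimethyl-1,3-dioxolan-4-yl]-5-[(4-methoxybenzyl)oxy]-3-methylpent-2-en-1-yl]oxy}dimethylsilane
Product: 12 (2S,3R,4E)-3-[(tert-butyldimethylsilyl)oxy]-7-[(4-methoxybenzyl)oxy]-5-methylhept-4-ene-1,2-diol
Conditions: AcOH/THF/H2O (3:1:1), 40 °C
Reagents that add atoms: none
Why: acid-catalysed acetal hydrolysis; a terminal acetonide is cleaved faster than a hindered secondary TBS ether or a PMB ether.

Step 9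
Reactants: 12 (2S,3R,4E)-3-[(tert-butyldimethylsilyl)oxy]-7-[(4-methoxybenzyl)oxy]-5-methylhept-4-ene-1,2-diol
Product: 13 tert-butyl{[(1R,2E)-5-[(4-methoxybenzyl)oxy]-1-[(4S)-2-(4-methoxyphenyl)-1,3-dioxolan-4-yl]-3-methylpent-2-en-1-yl]oxy}dimethylsilane (both epimers at the acetal carbon)
Conditions: 4-MeOC6H4CH(OMe)2, PPTS (cat.), CH2Cl2, rt
Reagents that add atoms: 4-methoxybenzaldehyde dimethyl acetal COC(OC)c1ccc(OC)cc1
Why: transacetalisation of the 1,2-diol to the p-methoxybenzylidene acetal; the new acetal centre is inconsequential because it is destroyed in the next step.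

Step 10
Reactants: 13 tert-butyl{[(1R,2E)-5-[(4-methoxybenzyl)oxy]-1-[(4S)-2-(4-methoxyphenyl)-1,3-dioxolan-4-yl]-3-methylpent-2-en-1-yl]oxy}dimethylsilane
Product: 14 (2S,3R,4E)-3-[(tert-butyldimethylsilyl)oxy]-2,7-bis[(4-methoxybenzyl)oxy]-5-methylhept-4-en-1-ol
Conditions: i-Bu2AlH (3 equiv), CH2Cl2, −78 → 0 °C
Reagents that add atoms: none
Why: regioselective reductive acetal opening; aluminium binds the less hindered primary oxygen, whose C–O bond breaks, so the PMB group stays on the secondary (C6) oxygen.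

Step 11
Reactants: 14 (2S,3R,4E)-3-[(tert-butyldimethylsilyl)oxy]-2,7-bis[(4-methoxybenzyl)oxy]-5-methylhept-4-en-1-ol
Product: 15 (2R,3R,4E)-3-[(tert-butyldimethylsilyl)oxy]-2,7-bis[(4-methoxybenzyl)oxy]-5-methylhept-4-enal
Conditions: Dess–Martin periodinane, NaHCO3, CH2Cl2, 0 °C → rt; used at once
Reagents that add atoms: none
Why: Dess–Martin oxidation under buffered, non-basic conditions gives the α-alkoxy aldehyde without epimerisation (the descriptor at C-2 changes only through CIP priorities).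

**East fragment**

Step 12
Reactants: 16 prop-2-yn-1-ol
Product: 17 1-methoxy-4-[(prop-2-yn-1-yloxy)methyl]benzene
Conditions: NaH, PMBCl, Bu4NI (cat.), THF/DMF, 0 °C → rt
Reagents that add atoms: 4-methoxybenzyl chloride COc1ccc(CCl)cc1
Why: Williamson ether synthesis on the alkoxide.

Step 13
Reactants: 17 1-methoxy-4-[(prop-2-yn-1-yloxy)methyl]benzene; 18 1,1,3-trichloroprop-1-ene
Product: 19 1-{[(6,6-dichlorohex-5-en-2-yn-1-yl)oxy]methyl}-4-methoxybenzene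
Conditions: CuI (10 mol%), NaI (10 mol%), K2CO3, DMF, rt
Reagents that add atoms: none
Why: copper-catalysed alkynyl–allyl coupling; the copper acetylide displaces the allylic chloride at CH2 (SN2) because the SN2' terminus carries two chlorines, giving the skipped enyne under weakly basic conditions.

Step 14
Reactants: 19 1-{[(6,6-dichlorohex-5-en-2-yn-1-yl)oxy]methyl}-4-methoxybenzene; 20 2-(2-bromoethyl)-2-methyl-1,3-dioxolane
Product: 22 2-{(3Z)-3-chloro-8-[(4-methoxybenzyl)oxy]oct-3-en-6-yn-1-yl}-2-methyl-1,3-dioxolane, via alkylzinc bromide 21 (not isolated)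
Conditions: 20, Zn dust, LiCl, THF, 50 °C; then 19, PdCl2(DPEphos) (3 mol%), THF/DMF, rt → 50 °C
Reagents that add atoms: none
Why: Negishi trans-selective monoalkylation of a 1,1-dichloroalkene; oxidative addition occurs at the less hindered C–Cl bond trans to the alkyl chain, so the remaining chlorine is cis to C14, which is the (Z)-vinyl chloride of the target.

Step 15
Reactants: 22 2-{(3Z)-3-chloro-8-[(4-methoxybenzyl)oxy]oct-3-en-6-yn-1-yl}-2-methyl-1,3-dioxolane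
Product: 23 (5Z)-5-chloro-10-[(4-methoxybenzyl)oxy]dec-5-en-8-yn-2-one
Conditions: PPTS, acetone/H2O, 60 °C
Reagents that add atoms: water O
Why: mild acid-catalysed ketal hydrolysis, which leaves the PMB ether, the vinyl chloride and the skipped enyne intact.

Step 16
Reactants: 23 (5Z)-5-chloro-10-[(4-methoxybenzyl)oxy]dec-5-en-8-yn-2-one
Product: 25 {[(5Z)-5-chloro-10-[(4-methoxybenzyl)oxy]deca-1,5-dien-8-yn-2-yl]oxy}trimethylsilane, via lithium enolate 24 (not isolated)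
Conditions: LiN(SiMe3)2, THF, −78 °C; then Me3SiCl, Et3N, −78 °C → rt
Reagents that add atoms: chlorotrimethylsilane C[Si](C)(C)Cl
Why: kinetic deprotonation of a methyl ketone at the methyl group followed by O-silylation gives the terminal silyl enol ether needed for the Mukaiyama aldol.

**Fragment union and completion**

Step 17
Reactants: 15 (2R,3R,4E)-3-[(tert-butyldimethylsilyl)oxy]-2,7-bis[(4-methoxybenzyl)oxy]-5-methylhept-4-enal; 25 {[(5Z)-5-chloro-10-[(4-methoxybenzyl)oxy]deca-1,5-dien-8-yn-2-yl]oxy}trimethylsilane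
Product: 27 (3E,5R,6S,7R,12Z)-5-[(tert-butyldimethylsilyl)oxy]-12-chloro-7-hydroxy-1,6,17-tris[(4-methoxybenzyl)oxy]-3-methylheptadeca-3,12-dien-15-yn-9-one, via silylated aldol 26 (not isolated)
Conditions: 15, MgBr2·OEt2 (3 equiv), CH2Cl2, −78 °C; 25 (1.5 equiv), −78 → −20 °C; then 1 M HCl, THF, 0 °C
Reagents that add atoms: none
Why: chelation-controlled Mukaiyama aldol; magnesium bridges the aldehyde and α-PMB ether oxygens (Cram chelate) and the enol silane attacks the face away from the C5 substituent, setting C7 (R) syn to the C6 oxygen.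

Step 18
Reactants: 27 (3E,5R,6S,7R,12Z)-5-[(tert-butyldimethylsilyl)oxy]-12-chloro-7-hydroxy-1,6,17-tris[(4-methoxybenzyl)oxy]-3-methylheptadeca-3,12-dien-15-yn-9-one
Product: 28 (3E,5R,6S,7R,9S,12Z)-5-[(tert-butyldimethylsilyl)oxy]-12-chloro-9-hydroxy-1,6,17-tris[(4-methoxybenzyl)oxy]-3-methylheptadeca-3,12-dien-15-yn-7-yl acetate
Conditions: SmI2 (30 mol%), MeCHO (10 equiv), THF, −10 °C
Reagents that add atoms: acetaldehyde CC=O
Why: Evans–Tishchenko reduction; the samarium-bound hemiacetal of the C7 hydroxyl delivers hydride intramolecularly through a chair transition state, giving the 1,3-anti C9 carbinol (S) and leaving C7 as its acetate.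

Step 19
Reactants: 28 (3E,5R,6S,7R,9S,12Z)-5-[(tert-butyldimethylsilyl)oxy]-12-chloro-9-hydroxy-1,6,17-tris[(4-methoxybenzyl)oxy]-3-methylheptadeca-3,12-dien-15-yn-7-yl acetate
Product: 29 (3E,5R,6S,7R,9S,12Z)-5-[(tert-butyldimethylsilyl)oxy]-12-chloro-1,6,17-tris[(4-methoxybenzyl)oxy]-3-methyl-9-[(methylsulfonyl)oxy]heptadeca-3,12-dien-15-yn-7-yl acetate
Conditions: MsCl, Et3N, CH2Cl2, 0 °C
Reagents that add atoms: methanesulfonyl chloride CS(=O)(=O)Cl
Why: sulfonylation of the only free hydroxyl turns C9 into a leaving group with retention.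

Step 20
Reactants: 29 (3E,5R,6S,7R,9S,12Z)-5-[(tert-butyldimethylsilyl)oxy]-12-chloro-1,6,17-tris[(4-methoxybenzyl)oxy]-3-methyl-9-[(methylsulfonyl)oxy]heptadeca-3,12-dien-15-yn-7-yl acetate
Product: 30 (3E,5R,6S,7R,9S,12Z)-5-[(tert-butyldimethylsilyl)oxy]-12-chloro-1,6,17-trihydroxy-3-methyl-9-[(methylsulfonyl)oxy]heptadeca-3,12-dien-15-yn-7-yl acetate
Conditions: DDQ (3.6 equiv), CH2Cl2/pH 7 buffer (10:1), 0 °C → rt
Reagents that add atoms: none
Why: oxidative cleavage of the three PMB ethers by DDQ frees the C6, C1 and C17 hydroxyls, while the silyl ether, acetate, mesylate, alkenes and alkyne are inert.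

Step 21
Reactants: 30 (3E,5R,6S,7R,9S,12Z)-5-[(tert-butyldimethylsilyl)oxy]-12-chloro-1,6,17-trihydroxy-3-methyl-9-[(methylsulfonyl)oxy]heptadeca-3,12-dien-15-yn-7-yl acetate
Product: 32 (2S,3R,5R)-2-{(1R,2E)-1-[(tert-butyldimethylsilyl)oxy]-5-hydroxy-3-methylpent-2-en-1-yl}-5-[(3Z)-3-chloro-8-hydroxyoct-3-en-6-yn-1-yl]oxolan-3-ol, via oxolane acetate 31 (not isolated)
Conditions: K2CO3, MeOH, 0 °C → rt
Reagents that add atoms: none
Why: intramolecular Williamson etherification (5-exo-tet SN2); the C6 hydroxyl displaces the C9 mesylate with inversion to give the 2,5-trans ring A with C9 (R), and the acetate is then methanolysed.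

Step 22
Reactants: 32 (2S,3R,5R)-2-{(1R,2E)-1-[(tert-butyldimethylsilyl)oxy]-5-hydroxy-3-methylpent-2-en-1-yl}-5-[(3Z)-3-chloro-8-hydroxyoct-3-en-6-yn-1-yl]oxolan-3-ol
Product: 33 (2S,3R,5R)-2-{(1R,2E)-1-[(tert-butyldimethylsilyl)oxy]-5-hydroxy-3-methylpent-2-en-1-yl}-5-[(3Z,6Z)-3-chloro-8-hydroxy-7-(tributylstannyl)octa-3,6-dien-1-yl]oxolan-3-ol
Conditions: [Cp*RuCl]4 (2.5 mol%), Bu3SnH (1.15 equiv), CH2Cl2, rt
Reagents that add atoms: tributyltin hydride CCCC[SnH](CCCC)CCCC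
Why: ruthenium-catalysed hydroxyl-directed trans-hydrostannation; tin goes to the alkyne carbon next to the propargylic OH and H adds anti, so C14 is cis to tin and trans to the CH2OH.

Step 23
Reactants: 33 (2S,3R,5R)-2-{(1R,2E)-1-[(tert-butyldimethylsilyl)oxy]-5-hydroxy-3-methylpent-2-en-1-yl}-5-[(3Z,6Z)-3-chloro-8-hydroxy-7-(tributylstannyl)octa-3,6-dien-1-yl]oxolan-3-ol; 34 ethyl (2Z)-3-iodoprop-2-enoate
Product: 36 (5E)-5-{(3Z)-4-chloro-6-[(2R,4R,5S)-5-{(1R,2E)-1-[(tert-butyldimethylsilyl)oxy]-5-hydroxy-3-methylpent-2-en-1-yl}-4-hydroxyoxolan-2-yl]hex-3-en-1-ylidene}-5,6-dihydro-2H-pyran-2-one, via hydroxy dienoate 35 (not isolated)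
Conditions: Pd(PPh3)4 (5 mol%), Cu(O2CC4H3S) (1.5 equiv), [Bu4N][Ph2PO2] (1.5 equiv), DMF, rt; then PPTS (cat.), CH2Cl2, rt
Reagents that add atoms: none
Why: copper-assisted Stille coupling with retention at both alkenyl partners, followed by lactonisation of the (Z)-enoate onto the cis-disposed CH2OH, builds ring B with the (E)-exocyclic alkene.

Step 24
Reactants: 36 (5E)-5-{(3Z)-4-chloro-6-[(2R,4R,5S)-5-{(1R,2E)-1-[(tert-butyldimethylsilyl)oxy]-5-hydroxy-3-methylpent-2-en-1-yl}-4-hydroxyoxolan-2-yl]hex-3-en-1-ylidene}-5,6-dihydro-2H-pyran-2-one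
Product: 38 (3E,5R)-5-[(tert-butyldimethylsilyl)oxy]-5-[(2S,3R,5R)-5-{(3Z,6E)-3-chloro-6-(6-oxo-2H-pyran-3(6H)-ylidene)hex-3-en-1-yl}-3-hydroxyoxolan-2-yl]-3-methylpent-3-enoic acid, via aldehyde 37 (not isolated)
Conditions: TEMPO (20 mol%), PhI(OAc)2 (1.2 equiv), CH2Cl2, rt; then NaClO2, NaH2PO4, 2-methyl-2-butene, t-BuOH/H2O, 0 °C → rt
Reagents that add atoms: sodium chlorite [Na+].[O-]Cl=O
Why: TEMPO/PhI(OAc)2 oxidises the primary alcohol in preference to the hindered secondary ring hydroxyl, and Pinnick oxidation of the crude β,γ-unsaturated aldehyde gives the acid without moving the alkene.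

Step 25
Reactants: 38 (3E,5R)-5-[(tert-butyldimethylsilyl)oxy]-5-[(2S,3R,5R)-5-{(3Z,6E)-3-chloro-6-(6-oxo-2H-pyran-3(6H)-ylidene)hex-3-en-1-yl}-3-hydroxyoxolan-2-yl]-3-methylpent-3-enoic acid
Product: 39 (3E,5R)-5-[(2S,3R,5R)-5-{(3Z,6E)-3-chloro-6-(6-oxo-2H-pyran-3(6H)-ylidene)hex-3-en-1-yl}-3-hydroxyoxolan-2-yl]-5-hydroxy-3-methylpent-3-enoic acid
Conditions: HF·pyridine, pyridine, THF, 0 °C → rt
Reagents that add atoms: none
Why: buffered fluoride desilylation removes the last protecting group without opening the lactone or ionising the allylic alcohol.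

## Compound list

1 | but-3-yn-1-ol | C#CCCO | starting material
2 | 1-[(but-3-yn-1-yloxy)methyl]-4-methoxybenzene | C#CCCOCc1ccc(OC)cc1 | intermediate
3 | methyl (4S)-2,2-dimethyl-1,3-dioxolane-4-carboxylate | COC(=O)[C@@H]1COC(C)(C)O1 | starting material
4 | (4S)-N-methoxy-N,2,2-trimethyl-1,3-dioxolane-4-carboxamide | CON(C)C(=O)[C@@H]1COC(C)(C)O1 | intermediate
5 | lithium 4-[(4-methoxybenzyl)oxy]but-1-yn-1-ide | [Li]C#CCCOCc1ccc(OC)cc1 | intermediate
6 | 1-[(4S)-2,2-dimethyl-1,3-dioxolan-4-yl]-5-[(4-methoxybenzyl)oxy]pent-2-yn-1-one | O=C(C#CCCOCc1ccc(OC)cc1)[C@@H]1COC(C)(C)O1 | intermediate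
7 | (1R)-1-[(4S)-2,2-dimethyl-1,3-dioxolan-4-yl]-5-[(4-methoxybenzyl)oxy]pent-2-yn-1-ol | COc1ccc(COCCC#C[C@@H](O)[C@@H]2COC(C)(C)O2)cc1 | intermediate
8 | sodium bis(2-methoxyethoxy)aluminate with Al bound to the carbinol oxygen and to C-3 of the alkene (five-membered oxaaluminacycle) | [Na+].COCCO[Al-]1(OCCOC)O[C@@H]([C@@H]2COC(C)(C)O2)C=C1CCOCc1ccc(OC)cc1 | intermediate
9 | (1R,2Z)-1-[(4S)-2,2-dimethyl-1,3-dioxolan-4-yl]-3-iodo-5-[(4-methoxybenzyl)oxy]pent-2-en-1-ol | I/C(=C\[C@@H](O)[C@@H]1COC(C)(C)O1)CCOCc1ccc(OC)cc1 | intermediate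
10 | (1R,2E)-1-[(4S)-2,2-dimethyl-1,3-dioxolan-4-yl]-5-[(4-methoxybenzyl)oxy]-3-methylpent-2-en-1-ol | C/C(=C\[C@@H](O)[C@@H]1COC(C)(C)O1)CCOCc1ccc(OC)cc1 | intermediate
11 | tert-butyl{[(1R,2E)-1-[(4S)-2,2-dimethyl-1,3-dioxolan-4-yl]-5-[(4-methoxybenzyl)oxy]-3-methylpent-2-en-1-yl]oxy}dimethylsilane | C/C(=C\[C@@H](O[Si](C)(C)C(C)(C)C)[C@@H]1COC(C)(C)O1)CCOCc1ccc(OC)cc1 | intermediate
12 | (2S,3R,4E)-3-[(tert-butyldimethylsilyl)oxy]-7-[(4-methoxybenzyl)oxy]-5-methylhept-4-ene-1,2-diol | C/C(=C\[C@@H](O[Si](C)(C)C(C)(C)C)[C@@H](O)CO)CCOCc1ccc(OC)cc1 | intermediate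
13 | tert-butyl{[(1R,2E)-5-[(4-methoxybenzyl)oxy]-1-[(4S)-2-(4-methoxyphenyl)-1,3-dioxolan-4-yl]-3-methylpent-2-en-1-yl]oxy}dimethylsilane (acetal epimers) | C/C(=C\[C@@H](O[Si](C)(C)C(C)(C)C)[C@@H]1COC(c2ccc(OC)cc2)O1)CCOCc1ccc(OC)cc1 | intermediate
14 | (2S,3R,4E)-3-[(tert-butyldimethylsilyl)oxy]-2,7-bis[(4-methoxybenzyl)oxy]-5-methylhept-4-en-1-ol | C/C(=C\[C@@H](O[Si](C)(C)C(C)(C)C)[C@@H](OCc1ccc(OC)cc1)CO)CCOCc1ccc(OC)cc1 | intermediate
15 | (2R,3R,4E)-3-[(tert-butyldimethylsilyl)oxy]-2,7-bis[(4-methoxybenzyl)oxy]-5-methylhept-4-enal | C/C(=C\[C@@H](O[Si](C)(C)C(C)(C)C)[C@@H](OCc1ccc(OC)cc1)C=O)CCOCc1ccc(OC)cc1 | intermediate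
16 | prop-2-yn-1-ol | C#CCO | starting material
17 | 1-methoxy-4-[(prop-2-yn-1-yloxy)methyl]benzene | C#CCOCc1ccc(OC)cc1 | intermediate
18 | 1,1,3-trichloroprop-1-ene | ClCC=C(Cl)Cl | starting material
19 | 1-{[(6,6-dichlorohex-5-en-2-yn-1-yl)oxy]methyl}-4-methoxybenzene | ClC(Cl)=CCC#CCOCc1ccc(OC)cc1 | intermediate
20 | 2-(2-bromoethyl)-2-methyl-1,3-dioxolane | CC1(CCBr)OCCO1 | starting material
21 | bromo[2-(2-methyl-1,3-dioxolan-2-yl)ethyl]zinc | CC1(CC[Zn]Br)OCCO1 | intermediate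
22 | 2-{(3Z)-3-chloro-8-[(4-methoxybenzyl)oxy]oct-3-en-6-yn-1-yl}-2-methyl-1,3-dioxolane | CC1(CC/C(Cl)=C/CC#CCOCc2ccc(OC)cc2)OCCO1 | intermediate
23 | (5Z)-5-chloro-10-[(4-methoxybenzyl)oxy]dec-5-en-8-yn-2-one | CC(=O)CC/C(Cl)=C/CC#CCOCc1ccc(OC)cc1 | intermediate
24 | lithium (5Z)-5-chloro-10-[(4-methoxybenzyl)oxy]deca-1,5-dien-8-yn-2-olate | [Li]OC(=C)CC/C(Cl)=C/CC#CCOCc1ccc(OC)cc1 | intermediate
25 | {[(5Z)-5-chloro-10-[(4-methoxybenzyl)oxy]deca-1,5-dien-8-yn-2-yl]oxy}trimethylsilane | C=C(O[Si](C)(C)C)CC/C(Cl)=C/CC#CCOCc1ccc(OC)cc1 | intermediate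
26 | (3E,5R,6S,7R,12Z)-5-[(tert-butyldimethylsilyl)oxy]-12-chloro-1,6,17-tris[(4-methoxybenzyl)oxy]-3-methyl-7-[(trimethylsilyl)oxy]heptadeca-3,12-dien-15-yn-9-one | C/C(=C\[C@@H](O[Si](C)(C)C(C)(C)C)[C@@H](OCc1ccc(OC)cc1)[C@H](O[Si](C)(C)C)CC(=O)CC/C(Cl)=C/CC#CCOCc1ccc(OC)cc1)CCOCc1ccc(OC)cc1 | intermediate
27 | (3E,5R,6S,7R,12Z)-5-[(tert-butyldimethylsilyl)oxy]-12-chloro-7-hydroxy-1,6,17-tris[(4-methoxybenzyl)oxy]-3-methylheptadeca-3,12-dien-15-yn-9-one | C/C(=C\[C@@H](O[Si](C)(C)C(C)(C)C)[C@@H](OCc1ccc(OC)cc1)[C@H](O)CC(=O)CC/C(Cl)=C/CC#CCOCc1ccc(OC)cc1)CCOCc1ccc(OC)cc1 | intermediate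
28 | (3E,5R,6S,7R,9S,12Z)-5-[(tert-butyldimethylsilyl)oxy]-12-chloro-9-hydroxy-1,6,17-tris[(4-methoxybenzyl)oxy]-3-methylheptadeca-3,12-dien-15-yn-7-yl acetate | C/C(=C\[C@@H](O[Si](C)(C)C(C)(C)C)[C@@H](OCc1ccc(OC)cc1)[C@H](OC(C)=O)C[C@@H](O)CC/C(Cl)=C/CC#CCOCc1ccc(OC)cc1)CCOCc1ccc(OC)cc1 | intermediate
29 | (3E,5R,6S,7R,9S,12Z)-5-[(tert-butyldimethylsilyl)oxy]-12-chloro-1,6,17-tris[(4-methoxybenzyl)oxy]-3-methyl-9-[(methylsulfonyl)oxy]heptadeca-3,12-dien-15-yn-7-yl acetate | C/C(=C\[C@@H](O[Si](C)(C)C(C)(C)C)[C@@H](OCc1ccc(OC)cc1)[C@H](OC(C)=O)C[C@@H](OS(C)(=O)=O)CC/C(Cl)=C/CC#CCOCc1ccc(OC)cc1)CCOCc1ccc(OC)cc1 | intermediate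
30 | (3E,5R,6S,7R,9S,12Z)-5-[(tert-butyldimethylsilyl)oxy]-12-chloro-1,6,17-trihydroxy-3-methyl-9-[(methylsulfonyl)oxy]heptadeca-3,12-dien-15-yn-7-yl acetate | C/C(=C\[C@@H](O[Si](C)(C)C(C)(C)C)[C@@H](O)[C@H](OC(C)=O)C[C@@H](OS(C)(=O)=O)CC/C(Cl)=C/CC#CCO)CCO | intermediate
31 | (2S,3R,5R)-2-{(1R,2E)-1-[(tert-butyldimethylsilyl)oxy]-5-hydroxy-3-methylpent-2-en-1-yl}-5-[(3Z)-3-chloro-8-hydroxyoct-3-en-6-yn-1-yl]oxolan-3-yl acetate | C/C(=C\[C@@H](O[Si](C)(C)C(C)(C)C)[C@H]1O[C@H](CC/C(Cl)=C/CC#CCO)C[C@H]1OC(C)=O)CCO | intermediate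
32 | (2S,3R,5R)-2-{(1R,2E)-1-[(tert-butyldimethylsilyl)oxy]-5-hydroxy-3-methylpent-2-en-1-yl}-5-[(3Z)-3-chloro-8-hydroxyoct-3-en-6-yn-1-yl]oxolan-3-ol | C/C(=C\[C@@H](O[Si](C)(C)C(C)(C)C)[C@H]1O[C@H](CC/C(Cl)=C/CC#CCO)C[C@H]1O)CCO | intermediate
33 | (2S,3R,5R)-2-{(1R,2E)-1-[(tert-butyldimethylsilyl)oxy]-5-hydroxy-3-methylpent-2-en-1-yl}-5-[(3Z,6Z)-3-chloro-8-hydroxy-7-(tributylstannyl)octa-3,6-dien-1-yl]oxolan-3-ol | C/C(=C\[C@@H](O[Si](C)(C)C(C)(C)C)[C@H]1O[C@H](CC/C(Cl)=C/C/C=C(\[Sn](CCCC)(CCCC)CCCC)CO)C[C@H]1O)CCO | intermediate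
34 | ethyl (2Z)-3-iodoprop-2-enoate | CCOC(=O)/C=C\I | starting material
35 | ethyl (2Z,4E,7Z)-8-chloro-10-{(2R,4R,5S)-5-[(1R,2E)-1-[(tert-butyldimethylsilyl)oxy]-5-hydroxy-3-methylpent-2-en-1-yl]-4-hydroxyoxolan-2-yl}-4-(hydroxymethyl)deca-2,4,7-trienoate | C/C(=C\[C@@H](O[Si](C)(C)C(C)(C)C)[C@H]1O[C@H](CC/C(Cl)=C/C/C=C(\C=C/C(=O)OCC)CO)C[C@H]1O)CCO | intermediate
36 | (5E)-5-{(3Z)-4-chloro-6-[(2R,4R,5S)-5-{(1R,2E)-1-[(tert-butyldimethylsilyl)oxy]-5-hydroxy-3-methylpent-2-en-1-yl}-4-hydroxyoxolan-2-yl]hex-3-en-1-ylidene}-5,6-dihydro-2H-pyran-2-one | C/C(=C\[C@@H](O[Si](C)(C)C(C)(C)C)[C@H]1O[C@H](CC/C(Cl)=C/C/C=C2\C=CC(=O)OC2)C[C@H]1O)CCO | intermediate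
37 | (3E,5R)-5-[(tert-butyldimethylsilyl)oxy]-5-[(2S,3R,5R)-5-{(3Z,6E)-3-chloro-6-(6-oxo-2H-pyran-3(6H)-ylidene)hex-3-en-1-yl}-3-hydroxyoxolan-2-yl]-3-methylpent-3-enal | C/C(=C\[C@@H](O[Si](C)(C)C(C)(C)C)[C@H]1O[C@H](CC/C(Cl)=C/C/C=C2\C=CC(=O)OC2)C[C@H]1O)CC=O | intermediate
38 | (3E,5R)-5-[(tert-butyldimethylsilyl)oxy]-5-[(2S,3R,5R)-5-{(3Z,6E)-3-chloro-6-(6-oxo-2H-pyran-3(6H)-ylidene)hex-3-en-1-yl}-3-hydroxyoxolan-2-yl]-3-methylpent-3-enoic acid | C/C(=C\[C@@H](O[Si](C)(C)C(C)(C)C)[C@H]1O[C@H](CC/C(Cl)=C/C/C=C2\C=CC(=O)OC2)C[C@H]1O)CC(=O)O | intermediate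
39 | (3E,5R)-5-[(2S,3R,5R)-5-{(3Z,6E)-3-chloro-6-(6-oxo-2H-pyran-3(6H)-ylidene)hex-3-en-1-yl}-3-hydroxyoxolan-2-yl]-5-hydroxy-3-methylpent-3-enoic acid | C/C(=C\[C@@H](O)[C@H]1O[C@H](CC/C(Cl)=C/C/C=C2\C=CC(=O)OC2)C[C@H]1O)CC(=O)O | target

## Step count and risk assessment

Total step count: 25 (west fragment steps 1–11, east fragment steps 12–16, union and completion steps 17–25).
Longest linear sequence: 19 steps (3 → 4 → 6 → 7 → 9 → 10 → 11 → 12 → 13 → 14 → 15 → 27 → 28 → 29 → 30 → 32 → 33 → 36 → 38 → 39).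

Three steps most likely to fail:

Step 17, the fragment-uniting aldol. MgBr2·OEt2 is a weak activator for a ketone-derived enol silane, the three PMB ethers limit the choice of stronger Lewis acids, and any internal enol silane isomer in 25 gives regioisomeric adducts.

Step 21, the SN2 closure of ring A. Elimination of the secondary mesylate, acetate or silyl migration to the C6 oxygen, or competing oxetane formation could erode the yield. The fallback sets out from aldol 27 and forms the ring by reduction instead of displacement. DDQ (CH2Cl2/pH 7 buffer) removes the three PMB groups, and the freed C6 hydroxyl adds to the C9 ketone to give the cyclic hemiketal (4R,5S)-2-[(3Z)-3-chloro-8-hydroxyoct-3-en-6-yn-1-yl]-5-{(1R,2E)-1-[(tert-butyldimethylsilyl)oxy]-5-hydroxy-3-methylpent-2-en-1-yl}oxolane-2,4-diol F1 (anomer mixture). Et3SiH with BF3·OEt2 (CH2Cl2, −78 °C) reduces the derived oxocarbenium ion. Hydride is expected to add cis to the C-3 hydroxyl (inside attack on the envelope), which gives the 2,5-trans ring; this selectivity is less certain than the SN2 inversion, which is why it is the fallback. It comes back to the route at 32.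

Step 23, the Stille coupling and lactonisation. Transmetalation of the hindered α-substituted alkenylstannane can be slow, which allows protodestannylation or isomerisation of the (Z)-iodoacrylate. The fallback sets out from stannane 33 and reverses the polarity of the coupling. Iodine (CH2Cl2, 0 °C) gives, with retention, the alkenyl iodide (2S,3R,5R)-2-{(1R,2E)-1-[(tert-butyldimethylsilyl)oxy]-5-hydroxy-3-methylpent-2-en-1-yl}-5-[(3Z,6Z)-3-chloro-8-hydroxy-7-iodoocta-3,6-dien-1-yl]oxolan-3-ol F2. Stille coupling of F2 with the unhindered ethyl (Z)-3-(tributylstannyl)acrylate (Pd2(dba)3, AsPh3, CuI, DMF, rt) gives hydroxy dienoate 35, which lactonises as before. The fallback comes back to the route at 36.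

## Further compounds

F1 | step 21 | (4R,5S)-2-[(3Z)-3-chloro-8-hydroxyoct-3-en-6-yn-1-yl]-5-{(1R,2E)-1-[(tert-butyldimethylsilyl)oxy]-5-hydroxy-3-methylpent-2-en-1-yl}oxolane-2,4-diol (anomer mixture) | C/C(=C\[C@@H](O[Si](C)(C)C(C)(C)C)[C@H]1OC(O)(CC/C(Cl)=C/CC#CCO)C[C@H]1O)CCO
F2 | step 23 | (2S,3R,5R)-2-{(1R,2E)-1-[(tert-butyldimethylsilyl)oxy]-5-hydroxy-3-methylpent-2-en-1-yl}-5-[(3Z,6Z)-3-chloro-8-hydroxy-7-iodoocta-3,6-dien-1-yl]oxolan-3-ol | C/C(=C\[C@@H](O[Si](C)(C)C(C)(C)C)[C@H]1O[C@H](CC/C(Cl)=C/C/C=C(\I)CO)C[C@H]1O)CCO
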